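## Retrosynthetic overview

1. Formed last: the benzene ring of the phthalide, by an Alder–Rickert reaction (Diels–Alder, then retro-Diels–Alder loss of ethylene) of 1,3-dimethoxycyclohexa-1,3-diene with a (4S)-4-acyloxy-2-ynoate; the lactone closes in the same pot.
2. Ynoate ⇐ (S)-vinyl carbinol (Br2, double dehydrobromination, ClCO2Me) ⇐ terminal (S)-epoxide + dimethylsulfonium methylide.
3. 5,5-Spiroketal ⇐ keto diol ⇐ acetone dimethylhydrazone alkylated at both α-carbons, by (S)-propylene oxide and by one end of a C2-symmetric bis-epoxide.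
4. Bis-epoxide ⇐ butane-1,4-diyl di-Grignard + 2 × (S)-epichlorohydrin. C3 and C2'' come from (S)-epichlorohydrin, C7'' from (S)-propylene oxide, C5'' is thermodynamic.
5. Ring order: two oxiranes → both tetrahydrofuran rings of the spiroketal together → benzene ring → γ-lactone.

Assumption: the spiro carbon of a 5,5-spiroketal is configurationally labile and barely biased by C2''/C7'' (about 1:1 at equilibrium), so 12–19 are written as the 5S epimer but carried as the 5S/5R mixture; the epimers are separated after step 6 and the 5''R material is re-equilibrated with acid and recycled.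

## Route

**Step 1**
Reactants: 1 1,4-dibromobutane; 2 (S)-epichlorohydrin
Product: 5 (2S,2'S)-2,2'-(hexane-1,6-diyl)bis(oxirane), via bis-Grignard reagent 3 (not isolated), via bis-chlorohydrin 4 (not isolated)
Conditions: Mg (2.4 equiv), THF, reflux; CuI (10 mol %), 2 (2.05 equiv), −40 → 0 °C; then 4 M aq NaOH, rt, 12 h
Reagents that add atoms: none
Why: Copper-catalysed Grignard opening of each epoxide at its CH2 terminus (SN2) followed by base-induced chlorohydrin ring closure never touches the C–O stereocentre, so both centres of 5 are the bought (S)-centre of 2.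

**Step 2**
Reactants: 6 acetone N,N-dimethylhydrazone; 7 (S)-propylene oxide; 5 (2S,2'S)-2,2'-(hexane-1,6-diyl)bis(oxirane)
Product: 9 (2S,8S)-2,8-dihydroxy-14-[(2S)-oxiran-2-yl]tetradecan-5-one N,N-dimethylhydrazone, via hydroxy hydrazone 8 (not isolated)
Conditions: 6, n-BuLi (1.05 equiv), THF, −78 → 0 °C; 7 (1.05 equiv), −78 → 0 °C; n-BuLi (1.1 equiv), −78 → 0 °C; cannulate into 5 (3 equiv), THF, −78 °C → rt; pH 7 buffer; excess 5 distilled off and reused
Reagents that add atoms: none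
Why: Corey–Enders-type α,α'-bis-alkylation of a dimethylhydrazone azaenolate (second metalation at the unsubstituted methyl) opens each epoxide at CH2, so C7'' and C2'' keep the bought configurations, and the threefold excess of C2-symmetric 5 ensures mono-opening.

**Step 3**
Reactants: 9 (2S,8S)-2,8-dihydroxy-14-[(2S)-oxiran-2-yl]tetradecan-5-one N,N-dimethylhydrazone
Product: 12 (3S)-9-[(2S,5S,7S)-7-methyl-1,6-dioxaspiro[4.4]nonan-2-yl]non-1-en-3-ol, via hydrazone triol 10 (not isolated), via keto triol 11 (not isolated)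
Conditions: Me3S+ I− (8 equiv), n-BuLi (7.5 equiv), THF, −10 °C → rt; then 1 M aq HCl, THF, rt, 3 h
Reagents that add atoms: trimethylsulfonium iodide, C[S+](C)C.[I-]
Why: Dimethylsulfonium methylide opens the epoxide at CH2 and the β-alkoxy sulfonium salt eliminates Me2S (one-carbon epoxide-to-allylic-alcohol homologation, carbinol centre untouched); acid then hydrolyses the hydrazone and the 1,4-hydroxy ketone on each side closes to the spiroketal under thermodynamic control (C5 about 1:1).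

**Step 4**
Reactants: 12 (3S)-9-[(2S,5S,7S)-7-methyl-1,6-dioxaspiro[4.4]nonan-2-yl]non-1-en-3-ol
Product: 13 (3S)-1,2-dibromo-9-[(2S,5S,7S)-7-methyl-1,6-dioxaspiro[4.4]nonan-2-yl]nonan-3-ol
Conditions: Br2 (1.05 equiv), NaHCO3 (solid), CH2Cl2, −78 °C; aq Na2S2O3
Reagents that add atoms: bromine, BrBr
Why: Electrophilic anti-addition of bromine to the terminal alkene is fast at −78 °C and the buffer protects the spiroketal; the new CHBr centre is an epimer mixture that step 5 erases.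

**Step 5**
Reactants: 13 (3S)-1,2-dibromo-9-[(2S,5S,7S)-7-methyl-1,6-dioxaspiro[4.4]nonan-2-yl]nonan-3-ol
Product: 15 methyl (4S)-4-[(methoxycarbonyl)oxy]-10-[(2S,5S,7S)-7-methyl-1,6-dioxaspiro[4.4]nonan-2-yl]dec-2-ynoate, via dilithium alkynolate 14 (not isolated)
Conditions: LiN(i-Pr)2 (4.6 equiv), THF, −78 → 0 °C; then ClCO2Me (3 equiv), −78 → 0 °C
Reagents that add atoms: methyl chloroformate, COC(=O)Cl
Why: Double E2 dehydrobromination (directly or through the epoxy bromide formed by the alkoxide) gives the lithium acetylide without breaking the C3–O bond, and the chloroformate acylates carbon and oxygen to give the activated ynoate with its hydroxyl masked.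

**Step 6**
Reactants: 15 methyl (4S)-4-[(methoxycarbonyl)oxy]-10-[(2S,5S,7S)-7-methyl-1,6-dioxaspiro[4.4]nonan-2-yl]dec-2-ynoate; 16 1,5-dimethoxycyclohexa-1,4-diene
Product: 20 (3S)-5,7-dimethoxy-3-{6-[(2S,5S,7S)-7-methyl-1,6-dioxaspiro[4.4]nonan-2-yl]hexyl}-2-benzofuran-1(3H)-one, via conjugated diene 17 (not isolated), via bicyclooctadiene adduct 18 (not isolated), via benzoate carbonate 19 (not isolated)
Conditions: 16 (4 equiv), dichloromaleic anhydride (5 mol %), neat, sealed tube, 160 °C, 16 h; evaporate; then K2CO3 (0.3 equiv), MeOH, rt; preparative HPLC; recovered 5''R epimer re-equilibrated (p-TsOH cat., CH2Cl2) and re-separated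
Reagents that add atoms: none
Why: Alder–Rickert reaction: the diene conjugated in situ adds to the ynoate (Diels–Alder, its nucleophilic CH terminus to the ynoate β-carbon, which places the ester ortho to OMe) and the bicyclo[2.2.2]octadiene aromatises by retro-Diels–Alder loss of ethylene; methoxide then cleaves the carbonate and the benzylic alkoxide lactonises onto the ortho ester with the C3–O bond, and hence (S), intact.

## Compound list

1 | 1,4-dibromobutane | BrCCCCBr | starting material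
2 | (S)-epichlorohydrin, (2S)-2-(chloromethyl)oxirane | ClC[C@@H]1CO1 | starting material
3 | butane-1,4-diylbis(magnesium bromide) | Br[Mg]CCCC[Mg]Br | intermediate
4 | (2S,9S)-1,10-dichlorodecane-2,9-diol (in the flask as its magnesium alkoxide) | ClC[C@@H](O)CCCCCC[C@H](O)CCl | intermediate
5 | (2S,2'S)-2,2'-(hexane-1,6-diyl)bis(oxirane) | C1O[C@H]1CCCCCC[C@H]1CO1 | intermediate
6 | acetone N,N-dimethylhydrazone | CC(C)=NN(C)C | starting material
7 | (S)-propylene oxide, (2S)-2-methyloxirane | C[C@H]1CO1 | starting material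
8 | (5S)-5-hydroxyhexan-2-one N,N-dimethylhydrazone (in the flask as its lithium alkoxide) | C[C@H](O)CCC(C)=NN(C)C | intermediate
9 | (2S,8S)-2,8-dihydroxy-14-[(2S)-oxiran-2-yl]tetradecan-5-one N,N-dimethylhydrazone | C[C@H](O)CCC(=NN(C)C)CC[C@@H](O)CCCCCC[C@H]1CO1 | intermediate
10 | (2S,8S,15S)-2,8,15-trihydroxyheptadec-16-en-5-one N,N-dimethylhydrazone | C[C@H](O)CCC(=NN(C)C)CC[C@@H](O)CCCCCC[C@H](O)C=C | intermediate
11 | (2S,8S,15S)-2,8,15-trihydroxyheptadec-16-en-5-one | C[C@H](O)CCC(=O)CC[C@@H](O)CCCCCC[C@H](O)C=C | intermediate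
12 | (3S)-9-[(2S,5S,7S)-7-methyl-1,6-dioxaspiro[4.4]nonan-2-yl]non-1-en-3-ol | C=C[C@H](CCCCCC[C@H]1CC[C@]2(CC[C@H](C)O2)O1)O | intermediate
13 | (3S)-1,2-dibromo-9-[(2S,5S,7S)-7-methyl-1,6-dioxaspiro[4.4]nonan-2-yl]nonan-3-ol (both C2 epimers) | BrCC(Br)[C@H](CCCCCC[C@H]1CC[C@]2(CC[C@H](C)O2)O1)O | intermediate
14 | dilithium salt (C1 and O) of (3S)-9-[(2S,5S,7S)-7-methyl-1,6-dioxaspiro[4.4]nonan-2-yl]non-1-yn-3-ol | [Li+].[Li+].[C-]#C[C@H](CCCCCC[C@H]1CC[C@]2(CC[C@H](C)O2)O1)[O-] | intermediate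
15 | methyl (4S)-4-[(methoxycarbonyl)oxy]-10-[(2S,5S,7S)-7-methyl-1,6-dioxaspiro[4.4]nonan-2-yl]dec-2-ynoate | COC(=O)C#C[C@H](CCCCCC[C@H]1CC[C@]2(CC[C@H](C)O2)O1)OC(=O)OC | intermediate
16 | 1,5-dimethoxycyclohexa-1,4-diene | COC1=CCC=C(OC)C1 | starting material
17 | 1,3-dimethoxycyclohexa-1,3-diene | COC1=CC(OC)=CCC1 | intermediate
18 | methyl 1,5-dimethoxy-3-{(1S)-1-[(methoxycarbonyl)oxy]-7-[(2S,5S,7S)-7-methyl-1,6-dioxaspiro[4.4]nonan-2-yl]heptyl}bicyclo[2.2.2]octa-2,5-diene-2-carboxylate (bridgehead epimers) | COC(=O)C1=C(C2CCC1(OC)C=C2OC)[C@H](CCCCCC[C@H]3CC[C@]4(CC[C@H](C)O4)O3)OC(=O)OC | intermediate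
19 | methyl 2,4-dimethoxy-6-{(1S)-1-[(methoxycarbonyl)oxy]-7-[(2S,5S,7S)-7-methyl-1,6-dioxaspiro[4.4]nonan-2-yl]heptyl}benzoate | COC(=O)c1c(OC)cc(OC)cc1[C@H](CCCCCC[C@H]2CC[C@]3(CC[C@H](C)O3)O2)OC(=O)OC | intermediate
20 | (3S)-5,7-dimethoxy-3-{6-[(2S,5S,7S)-7-methyl-1,6-dioxaspiro[4.4]nonan-2-yl]hexyl}-2-benzofuran-1(3H)-one | COc1cc(OC)c2c(c1)[C@H](CCCCCC[C@H]1CC[C@]3(CC[C@H](C)O3)O1)OC2=O | target

## Summary

Total step count: 6. Longest linear sequence: 6 steps (1 and 2 → 5 → 9 → 12 → 13 → 15 → 20).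

Steps most likely to fail:

**Step 2.** Mono-opening of C2-symmetric 5 is statistical, and the hydrazone must be alkylated twice in one pot. The fallback sets out from 2 and comes back at 12 with no statistical step. 1-Bromo-4-chlorobutane and Mg (THF, 0 °C) give 4-chlorobutylmagnesium bromide F1, which opens 2 (CuI 5 mol %, −40 °C); stirring with aq NaOH closes (2S)-1,7-dichloroheptan-2-ol F2 to (2S)-2-(5-chloropentyl)oxirane F3. The dianion made from 8 (6, 7 and n-BuLi as in step 2) opens F3 (1.1 equiv; the primary chloride is inert below 0 °C) to chloro hydrazone F4. Aqueous HCl (1 M) hydrolyses it to keto diol F5, which closes to spiroketal chloride F6. Mg (THF, reflux) converts F6 into Grignard reagent F7, which opens a further equivalent of 2 (CuI, −40 °C; aq NH4Cl) to chlorohydrin F8. Me3S+ I−/n-BuLi closes F8 to epoxide F9 in the flask and homologates it to 12.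

**Step 5.** Double dehydrobromination next to a free alkoxide and C,O-bis-acylation in one pot may give bromoalkene or partly acylated material. The fallback sets out from 12 and comes back at 14 without the dibromide. t-BuMe2SiCl/imidazole gives silyl ether F10; O3 (CH2Cl2, −78 °C) then PPh3 gives α-silyloxy aldehyde F11; dimethyl (1-diazo-2-oxopropyl)phosphonate, K2CO3, MeOH (Seyferth–Gilbert homologation in its Ohira–Bestmann form) gives silyl-protected alkyne F12; Bu4NF gives alkynol F13. n-BuLi (2.1 equiv, THF, −78 °C) turns F13 into 14, which is acylated as in step 5.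

**Step 6.** In situ conjugation of 16, a 160 °C cycloaddition on the fully elaborated ynoate and the lactonisation must all work in sequence. The fallback sets out from 15 and comes back at 20, building the arene by Diels–Alder/elimination with an acyclic diene instead. (E)-1,3-Dimethoxy-1-(trimethylsilyloxy)buta-1,3-diene (toluene, 80 °C) gives cyclohexadiene adduct F14, which aromatises by loss of methanol and is desilylated on dilute-acid work-up to salicylate F15. K2CO3/MeOH lactonises it to hydroxyphthalide F16, and MeI/K2CO3 (acetone, reflux) methylates the phenol to give 20.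

## Further compounds

F1 | step 2 | 4-chlorobutylmagnesium bromide | ClCCCC[Mg]Br
F2 | step 2 | (2S)-1,7-dichloroheptan-2-ol | ClC[C@@H](O)CCCCCCl
F3 | step 2 | (2S)-2-(5-chloropentyl)oxirane | ClCCCCC[C@H]1CO1
F4 | step 2 | (2S,8S)-13-chloro-2,8-dihydroxytridecan-5-one N,N-dimethylhydrazone | C[C@H](O)CCC(=NN(C)C)CC[C@@H](O)CCCCCCl
F5 | step 2 | (2S,8S)-13-chloro-2,8-dihydroxytridecan-5-one | C[C@H](O)CCC(=O)CC[C@@H](O)CCCCCCl
F6 | step 2 | (2S,5S,7S)-2-(5-chloropentyl)-7-methyl-1,6-dioxaspiro[4.4]nonane | ClCCCCC[C@H]1CC[C@]2(CC[C@H](C)O2)O1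
F7 | step 2 | {5-[(2S,5S,7S)-7-methyl-1,6-dioxaspiro[4.4]nonan-2-yl]pentyl}magnesium chloride | Cl[Mg]CCCCC[C@H]1CC[C@]2(CC[C@H](C)O2)O1
F8 | step 2 | (2S)-1-chloro-8-[(2S,5S,7S)-7-methyl-1,6-dioxaspiro[4.4]nonan-2-yl]octan-2-ol | ClC[C@@H](O)CCCCCC[C@H]1CC[C@]2(CC[C@H](C)O2)O1
F9 | step 2 | (2S)-2-{6-[(2S,5S,7S)-7-methyl-1,6-dioxaspiro[4.4]nonan-2-yl]hexyl}oxirane | C1O[C@H]1CCCCCC[C@H]1CC[C@]2(CC[C@H](C)O2)O1
F10 | step 5 | tert-butyl(dimethyl){[(3S)-9-[(2S,5S,7S)-7-methyl-1,6-dioxaspiro[4.4]nonan-2-yl]non-1-en-3-yl]oxy}silane | C=C[C@H](CCCCCC[C@H]1CC[C@]2(CC[C@H](C)O2)O1)O[Si](C)(C)C(C)(C)C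
F11 | step 5 | (2S)-2-{[tert-butyl(dimethyl)silyl]oxy}-8-[(2S,5S,7S)-7-methyl-1,6-dioxaspiro[4.4]nonan-2-yl]octanal | O=C[C@H](CCCCCC[C@H]1CC[C@]2(CC[C@H](C)O2)O1)O[Si](C)(C)C(C)(C)C
F12 | step 5 | tert-butyl(dimethyl){[(3S)-9-[(2S,5S,7S)-7-methyl-1,6-dioxaspiro[4.4]nonan-2-yl]non-1-yn-3-yl]oxy}silane | C#C[C@H](CCCCCC[C@H]1CC[C@]2(CC[C@H](C)O2)O1)O[Si](C)(C)C(C)(C)C
F13 | step 5 | (3S)-9-[(2S,5S,7S)-7-methyl-1,6-dioxaspiro[4.4]nonan-2-yl]non-1-yn-3-ol | C#C[C@H](CCCCCC[C@H]1CC[C@]2(CC[C@H](C)O2)O1)O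
F14 | step 6 | methyl 4,6-dimethoxy-2-{(1S)-1-[(methoxycarbonyl)oxy]-7-[(2S,5S,7S)-7-methyl-1,6-dioxaspiro[4.4]nonan-2-yl]heptyl}-6-[(trimethylsilyl)oxy]cyclohexa-1,4-diene-1-carboxylate | COC(=O)C1=C(CC(OC)=CC1(OC)O[Si](C)(C)C)[C@H](CCCCCC[C@H]2CC[C@]3(CC[C@H](C)O3)O2)OC(=O)OC
F15 | step 6 | methyl 2-hydroxy-4-methoxy-6-{(1S)-1-[(methoxycarbonyl)oxy]-7-[(2S,5S,7S)-7-methyl-1,6-dioxaspiro[4.4]nonan-2-yl]heptyl}benzoate | COC(=O)c1c(O)cc(OC)cc1[C@H](CCCCCC[C@H]2CC[C@]3(CC[C@H](C)O3)O2)OC(=O)OC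
F16 | step 6 | (3S)-7-hydroxy-5-methoxy-3-{6-[(2S,5S,7S)-7-methyl-1,6-dioxaspiro[4.4]nonan-2-yl]hexyl}-2-benzofuran-1(3H)-one | COc1cc(O)c2c(c1)[C@H](CCCCCC[C@H]1CC[C@]3(CC[C@H](C)O3)O1)OC2=O
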